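**Retrosynthetic overview** (locants are those of the target's 2-oxaspiro[4.5]decane core)
1. The enal is unmasked last from a Weinreb amide; the tetrahydrofuran comes from Williamson closure of a C3 alkoxide on a C1 tosylate; C3 comes from Nozaki–Hiyama–Kishi coupling of a C5-bound acetaldehyde with a (1E,3E,5E)-tetraenyl iodide, then CBS reduction.
2. The (Z)-tetrasubstituted alkene is fixed by a temporary bicyclic unsaturated δ-lactone (intramolecular HWE through a C6–CH2O tether); the C6 arm is then extended by vinyl cuprate and hydroboration.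
3. The C10 carbinol comes from enol-triflate methylation, hydroxyl-directed epoxidation and hydride opening; the C7 oxygen from a vinylogous Rubottom oxidation.
4. Key C–C bond (C5–C6): intermolecular organocatalytic Michael addition of methyl acetoacetate to a γ-silyloxy enal, then aldol condensation; quaternary C5 by trans-selective cinnamylation.
5. Ring order: cyclohexane (step 3), temporary δ-lactone (step 17, opened in step 18), tetrahydrofuran (step 31).

Convention: all intermediates carry the target's locants (C1 = CH2O carbon on C5, C4–C3 = the other arm on C5, C5 = quaternary carbon, C6 = CH with the side arm, C10 = carbon bearing CH3 and O); α is the ring face carrying the C1 arm, the C6 arm and the C10 oxygen, β the opposite face.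
Assumption: the C7 carbinol centre made in step 6 (drawn β) and the C3 carbinol centre made in step 28 (unassigned) are inconsequential, since both are oxidised later.

**Step 1**
Reactants: 1 (Z)-but-2-ene-1,4-diol
Product: 2 (Z)-4-[(tert-butyldiphenylsilyl)oxy]but-2-en-1-ol
Conditions: TBDPSCl (0.35 equiv), imidazole, THF, 0 °C
Reagents that add atoms: tert-butyl(chloro)diphenylsilane CC(C)(C)[Si](Cl)(c1ccccc1)c1ccccc1
Why: Statistical monosilylation of the symmetric diol used in excess (silyl ether formation, no stereocentre).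

**Step 2**
Reactants: 2 (Z)-4-[(tert-butyldiphenylsilyl)oxy]but-2-en-1-ol
Product: 3 (E)-4-[(tert-butyldiphenylsilyl)oxy]but-2-enal
Conditions: pyridinium chlorochromate [C5H5NH][CrO3Cl], NaOAc, CH2Cl2, rt
Reagents that add atoms: none
Why: Chromate oxidation of the allylic alcohol with concomitant Z-to-E isomerisation to the more stable enal (any residual Z isomer equilibrates under the amine catalysis of step 3).

**Step 3**
Reactants: 3 (E)-4-[(tert-butyldiphenylsilyl)oxy]but-2-enal; 4 methyl acetoacetate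
Product: 7 methyl (1S,6R)-6-{[(tert-butyldiphenylsilyl)oxy]methyl}-2-oxocyclohex-3-ene-1-carboxylate, via Michael adduct 5 (not isolated), via cyclic ketol 6 (not isolated)
Conditions: (S)-2-[diphenyl(trimethylsilyloxy)methyl]pyrrolidine (10 mol %), PhCO2H (10 mol %), toluene, 0 °C → rt; then p-TsOH·H2O (20 mol %), 45 °C
Reagents that add atoms: none
Why: Iminium-activated enantioselective Michael addition in which the diarylsilyloxymethyl group shields one face of the (E)-iminium ion, so the acetoacetate α-carbon adds to the open face of the enal β-carbon (sets C6), followed by acid-promoted intramolecular aldol condensation with the ester settling trans.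

**Step 4**
Reactants: 7 enone β-keto ester; 8 (E)-cinnamyl bromide
Product: 9 methyl (1R,6R)-6-{[(tert-butyldiphenylsilyl)oxy]methyl}-2-oxo-1-[(2E)-3-phenylprop-2-en-1-yl]cyclohex-3-ene-1-carboxylate
Conditions: K2CO3, acetone, 0 °C → rt
Reagents that add atoms: none
Why: C-alkylation of the doubly stabilised β-keto ester enolate occurs anti to the pseudo-axial C6 arm, creating quaternary C5 with cinnamyl β and CO2Me α (enolate allylation).

**Step 5**
Reactants: 9 cinnamylated enone ester
Product: 10 2-silyloxy-1,3-diene (C7=C8, C9=C10–OTBS)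
Conditions: TBSOTf, Et3N, CH2Cl2, 0 °C
Reagents that add atoms: tert-butyldimethylsilyl trifluoromethanesulfonate CC(C)(C)[Si](C)(C)OS(=O)(=O)C(F)(F)F
Why: With no α′-hydrogen left, soft enolisation can only remove the γ-hydrogen at C7, giving the linear silyl dienol ether.

**Step 6**
Reactants: 10 silyl dienol ether
Product: 11 γ-hydroxy enone (C7–OH β, C8=C9, C10=O)
Conditions: mCPBA, NaHCO3, CH2Cl2, −20 °C; aq. citric acid work-up
Reagents that add atoms: 3-chloroperoxybenzoic acid OOC(=O)c1cccc(Cl)c1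
Why: Vinylogous Rubottom oxidation, in which the peracid attacks the γ-terminus of the electron-rich diene (as with steroidal 3,5-dienol ethers) anti to the C6 arm and collapse regenerates the enone.

**Step 7**
Reactants: 11 γ-hydroxy enone
Product: 12 C7 tert-butyldimethylsilyl ether
Conditions: TBSCl, imidazole, DMF, rt
Reagents that add atoms: tert-butyl(chloro)dimethylsilane CC(C)(C)[Si](C)(C)Cl
Why: Routine silylation of the secondary allylic alcohol.

**Step 8**
Reactants: 12 silyloxy enone
Product: 14 enol triflate (C9=C10–OTf), via lithium enolate 13 (not isolated)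
Conditions: LiBH(s-Bu)3, THF, −78 °C; then N-(5-chloropyridin-2-yl)triflimide, −78 → 0 °C
Reagents that add atoms: N-(5-chloropyridin-2-yl)-1,1,1-trifluoro-N-(trifluoromethylsulfonyl)methanesulfonamide FC(F)(F)S(=O)(=O)N(c1ccc(Cl)cn1)S(=O)(=O)C(F)(F)F
Why: Conjugate hydride reduction of the β-unsubstituted enone gives a regiodefined enolate (C5 is quaternary) that is O-triflated (conjugate reduction–enolate trapping).

**Step 9**
Reactants: 14 enol triflate
Product: 15 trisubstituted alkene (C9=C10–CH3)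
Conditions: MeMgBr, Fe(acac)3 (5 mol %), THF/NMP, −30 °C
Reagents that add atoms: methylmagnesium bromide C[Mg]Br
Why: Iron-catalysed Kumada-type cross-coupling of the enol triflate is fast at low temperature and spares the hindered ester.

**Step 10**
Reactants: 15 alkene ester
Product: 16 homoallylic primary alcohol (C1–OH)
Conditions: LiAlH4, THF, 0 °C
Reagents that add atoms: none
Why: Hydride reduction of the only reducible group, the neopentylic methyl ester, gives the directing hydroxymethyl group.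

**Step 11**
Reactants: 16 homoallylic alcohol
Product: 17 9,10-α-epoxide
Conditions: VO(acac)2 (5 mol %), t-BuOOH, CH2Cl2, 0 °C → rt
Reagents that add atoms: tert-butyl hydroperoxide CC(C)(C)OO
Why: Vanadium-catalysed hydroxyl-directed epoxidation delivers oxygen to the trisubstituted ring alkene from the face of the CH2OH group, fixing the C10 oxygen cis to C1.

**Step 12**
Reactants: 17 epoxy alcohol
Product: 18 diol (C1–OH; C10 α-OH, β-CH3)
Conditions: LiBHEt3, THF, 0 °C → rt
Reagents that add atoms: none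
Why: Hydride opens the trisubstituted epoxide by SN2 attack at the less substituted C9, so the C10–O bond and its configuration are retained.

**Step 13**
Reactants: 18 diol
Product: 19 C1 tosylate
Conditions: TsCl, Et3N, 4-(dimethylamino)pyridine (cat.), CH2Cl2, 0 °C → rt
Reagents that add atoms: p-toluenesulfonyl chloride Cc1ccc(cc1)S(Cl)(=O)=O
Why: Sulfonylation is selective for the primary over the tertiary hydroxyl, and the neopentyl tosylate (no β-hydrogen, inert to intermolecular SN2) can be carried forward.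

**Step 14**
Reactants: 19 bis-silyl ether tosylate
Product: 20 triol (C6–CH2OH, C7–OH, C10–OH)
Conditions: HF·pyridine, pyridine, THF, 0 °C → rt
Reagents that add atoms: none
Why: Buffered fluoride cleaves both silyl ethers without base, avoiding oxetane formation from the hydroxy tosylate (desilylation).

**Step 15**
Reactants: 20 triol; 21 2-(diethoxyphosphoryl)propanoic acid
Product: 22 primary phosphonopropanoate ester
Conditions: DCC, 4-(dimethylamino)pyridine (cat.), CH2Cl2, −20 → 0 °C
Reagents that add atoms: none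
Why: Steglich esterification takes the primary alcohol in preference to the flanked secondary and the tertiary one.

**Step 16**
Reactants: 22 hydroxy phosphonate ester
Product: 23 C7 ketone
Conditions: Dess–Martin periodinane, NaHCO3, CH2Cl2, rt
Reagents that add atoms: none
Why: Near-neutral oxidation of the only oxidisable (secondary) alcohol gives the β-acyloxy ketone without elimination.

**Step 17**
Reactants: 23 keto phosphonate
Product: 24 bicyclic α,β-unsaturated δ-lactone
Conditions: LiCl, i-Pr2NEt, MeCN, rt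
Reagents that add atoms: none
Why: Intramolecular Horner–Wadsworth–Emmons olefination under Masamune–Roush conditions closes a six-membered lactone whose ring forces the carbonyl cis to C6 and the methyl cis to C8, which sets the alkene geometry.

**Step 18**
Reactants: 24 unsaturated lactone
Product: 25 (Z)-hydroxy Weinreb amide
Conditions: Me2AlN(OMe)Me (from AlMe3 + MeNHOMe), CH2Cl2, 0 °C → rt
Reagents that add atoms: N,O-dimethylhydroxylamine CNOC
Why: Weinreb aminolysis of the lactone frees the C6–CH2OH group and stores the future aldehyde as an amide with the alkene geometry unchanged.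

**Step 19**
Reactants: 25 hydroxy amide
Product: 26 primary iodide
Conditions: PPh3, I2, imidazole, CH2Cl2, 0 °C
Reagents that add atoms: iodine II
Why: Appel-type iodination of the primary alcohol under neutral conditions, with the product used at once.

**Step 20**
Reactants: 26 iodide
Product: 27 C6-allyl Weinreb amide
Conditions: (CH2=CH)2CuMgBr (from CH2=CHMgBr + CuI), THF, −40 → 0 °C
Reagents that add atoms: vinylmagnesium bromide C=C[Mg]Br
Why: SN2 substitution of the primary iodide by a cuprate, which neither adds to the Weinreb amide nor displaces the neopentyl tosylate.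

**Step 21**
Reactants: 27 allyl compound
Product: 29 C6 3-hydroxypropyl compound, via B-alkyl-9-BBN adduct 28 (not isolated)
Conditions: 9-BBN, THF, 0 °C → rt; then H2O2, aq. NaOH, 0 °C
Reagents that add atoms: hydrogen peroxide OO
Why: Anti-Markovnikov hydroboration–oxidation, since 9-BBN reacts with the monosubstituted terminal alkene far faster than with the styrenyl or the tetrasubstituted alkene.

**Step 22**
Reactants: 29 diol
Product: 30 bis(triethylsilyl) ether
Conditions: TESOTf, 2,6-lutidine, CH2Cl2, −78 → 0 °C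
Reagents that add atoms: triethylsilyl trifluoromethanesulfonate CC[Si](CC)(CC)OS(=O)(=O)C(F)(F)F
Why: The silyl triflate caps both the primary and the hindered tertiary hydroxyl before fragment union and ring closure.

**Step 23**
Reactants: 31 prop-2-yn-1-ol
Product: 33 (E)-3-iodo-2-methylprop-2-en-1-ol, via alkenylalane 32 (not isolated)
Conditions: AlMe3, Cp2ZrCl2 (25 mol %), CH2Cl2, 0 °C → rt; then I2, THF, −30 °C
Reagents that add atoms: trimethylaluminium C[Al](C)C; iodine II
Why: Negishi zirconium-catalysed carboalumination adds CH3 and Al syn across the alkyne (methyl to the internal carbon), and iodinolysis with retention gives the (E)-iodide.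

**Step 24**
Reactants: 33 iodo allylic alcohol
Product: 34 (E)-3-iodo-2-methylprop-2-enal
Conditions: MnO2, CH2Cl2, rt
Reagents that add atoms: none
Why: Selective allylic oxidation that leaves the vinyl iodide and its geometry untouched.

**Step 25**
Reactants: 35 geranyl bromide; 36 triethyl phosphite
Product: 37 diethyl geranylphosphonate
Conditions: neat, 130 °C
Reagents that add atoms: none
Why: Michaelis–Arbuzov reaction of the primary allylic bromide.

**Step 26**
Reactants: 37 diethyl geranylphosphonate; 34 iodo enal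
Product: 38 (1E,3E,5E)-1-iodo-2,6,10-trimethylundeca-1,3,5,9-tetraene
Conditions: KN(SiMe3)2, THF, −78 °C; then 34, −78 °C → rt
Reagents that add atoms: none
Why: Horner–Wadsworth–Emmons olefination of the allylic phosphonate anion forms the new disubstituted alkene with E selectivity.

**Step 27**
Reactants: 30 cinnamyl compound
Product: 40 C5-acetaldehyde (C3 aldehyde), via vicinal diol 39 (not isolated)
Conditions: OsO4 (2 mol %), NaIO4, 2,6-lutidine, dioxane/H2O, rt
Reagents that add atoms: osmium tetroxide O=[Os](=O)(=O)=O (oxygen carrier); sodium periodate [Na+].[O-]I(=O)(=O)=O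
Why: Lemieux–Johnson cleavage, in which OsO4 dihydroxylates only the accessible styrenyl alkene (the tetrasubstituted electron-poor one is inert) and periodate cleaves the diol.

**Step 28**
Reactants: 40 aldehyde; 38 tetraenyl iodide
Product: 41 polyenyl allylic alcohol (C3 epimers)
Conditions: CrCl2, NiCl2 (2 mol %), DMSO/THF, rt
Reagents that add atoms: none
Why: Nozaki–Hiyama–Kishi coupling, in which the alkenylchromium species forms with retention of geometry and adds only to the aldehyde in the presence of amide, tosylate and silyl ethers.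

**Step 29**
Reactants: 41 allylic alcohol
Product: 42 tetraenyl ketone
Conditions: MnO2, CH2Cl2, rt
Reagents that add atoms: none
Why: Neutral allylic oxidation converges both C3 epimers on one ketone.

**Step 30**
Reactants: 42 ketone
Product: 43 (3R)-allylic alcohol
Conditions: (S)-1-methyl-3,3-diphenyl-tetrahydro-1H,3H-pyrrolo[1,2-c][1,3,2]oxazaborole, catecholborane, toluene, −78 °C
Reagents that add atoms: none
Why: Corey–Bakshi–Shibata reduction, in which the polyenyl group acts as the large substituent so the (S)-catalyst delivers hydride to give the (R)-carbinol (C3 set by reagent control).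

**Step 31**
Reactants: 43 hydroxy tosylate
Product: 44 spiro-tetrahydrofuran
Conditions: NaH, THF/DMF, 0 → 40 °C
Reagents that add atoms: none
Why: Intramolecular Williamson etherification (5-exo-tet) of the C3 alkoxide on the neopentyl tosylate closes the ring with retention at C3.

**Step 32**
Reactants: 44 bis-silyl ether
Product: 45 diol Weinreb amide
Conditions: HF·pyridine, pyridine, THF, 0 °C
Reagents that add atoms: none
Why: Buffered fluoride removes both triethylsilyl ethers without ionising the allylic ether (desilylation).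

**Step 33**
Reactants: 45 Weinreb amide
Product: 46 target (CNP0220216.1)
Conditions: i-Bu2AlH, THF, −78 °C; aq. potassium sodium tartrate
Reagents that add atoms: none
Why: Hydride reduction of the Weinreb amide stops at a chelated hemiaminal that releases the (Z)-enal only on work-up, so there is no over-reduction or isomerisation.

**Compound list**
1 | (Z)-but-2-ene-1,4-diol | OC/C=C\CO | starting material
2 | (Z)-4-[(tert-butyldiphenylsilyl)oxy]but-2-en-1-ol | OC/C=C\CO[Si](c1ccccc1)(c1ccccc1)C(C)(C)C | intermediate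
3 | (E)-4-[(tert-butyldiphenylsilyl)oxy]but-2-enal | O=C/C=C/CO[Si](c1ccccc1)(c1ccccc1)C(C)(C)C | intermediate
4 | methyl acetoacetate | CC(=O)CC(=O)OC | starting material
5 | methyl (3R)-2-acetyl-3-{[(tert-butyldiphenylsilyl)oxy]methyl}-5-oxopentanoate (C2 epimers) | CC(=O)C(C(=O)OC)[C@H](CO[Si](c1ccccc1)(c1ccccc1)C(C)(C)C)CC=O | intermediate (not isolated)
6 | methyl (6R)-6-{[(tert-butyldiphenylsilyl)oxy]methyl}-4-hydroxy-2-oxocyclohexane-1-carboxylate (ketol; C1 and C4 epimers) | COC(=O)C1[C@H](CO[Si](c2ccccc2)(c2ccccc2)C(C)(C)C)CC(O)CC1=O | intermediate (not isolated)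
7 | methyl (1S,6R)-6-{[(tert-butyldiphenylsilyl)oxy]methyl}-2-oxocyclohex-3-ene-1-carboxylate | COC(=O)[C@H]1[C@H](CO[Si](c2ccccc2)(c2ccccc2)C(C)(C)C)CC=CC1=O | intermediate
8 | (E)-cinnamyl bromide | BrC/C=C/c1ccccc1 | starting material
9 | methyl (1R,6R)-6-{[(tert-butyldiphenylsilyl)oxy]methyl}-2-oxo-1-[(2E)-3-phenylprop-2-en-1-yl]cyclohex-3-ene-1-carboxylate (C5: CO2Me α, cinnamyl β; C6 arm α) | c1ccccc1/C=C/C[C@@]2(C(=O)OC)[C@H](CO[Si](c3ccccc3)(c4ccccc4)C(C)(C)C)CC=CC2=O | intermediate
10 | silyl dienol ether of 9 (C7=C8, C9=C10–OTBS; C5 and C6 as in 9) | c1ccccc1/C=C/C[C@@]2(C(=O)OC)[C@H](CO[Si](c3ccccc3)(c4ccccc4)C(C)(C)C)C=CC=C2O[Si](C)(C)C(C)(C)C | intermediate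
11 | γ-hydroxy enone (as 9 with C7–OH β) | c1ccccc1/C=C/C[C@@]2(C(=O)OC)[C@H](CO[Si](c3ccccc3)(c4ccccc4)C(C)(C)C)[C@@H](O)C=CC2=O | intermediate
12 | C7–OTBS enone (as 11, silylated) | c1ccccc1/C=C/C[C@@]2(C(=O)OC)[C@H](CO[Si](c3ccccc3)(c4ccccc4)C(C)(C)C)[C@@H](O[Si](C)(C)C(C)(C)C)C=CC2=O | intermediate
13 | lithium enolate (C9=C10–OLi) of the saturated ketone from 12 | c1ccccc1/C=C/C[C@@]2(C(=O)OC)[C@H](CO[Si](c3ccccc3)(c4ccccc4)C(C)(C)C)[C@@H](O[Si](C)(C)C(C)(C)C)CC=C2[O-].[Li+] | intermediate (not isolated)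
14 | enol triflate (C9=C10–OTf; C5: CO2Me α, cinnamyl β; C6: CH2OTBDPS α; C7: OTBS β) | c1ccccc1/C=C/C[C@@]2(C(=O)OC)[C@H](CO[Si](c3ccccc3)(c4ccccc4)C(C)(C)C)[C@@H](O[Si](C)(C)C(C)(C)C)CC=C2OS(=O)(=O)C(F)(F)F | intermediate
15 | methyl ester with C9=C10–CH3 alkene (other groups as 14) | c1ccccc1/C=C/C[C@@]2(C(=O)OC)[C@H](CO[Si](c3ccccc3)(c4ccccc4)C(C)(C)C)[C@@H](O[Si](C)(C)C(C)(C)C)CC=C2C | intermediate
16 | primary alcohol (C1–OH α on C5; C9=C10–CH3) | c1ccccc1/C=C/C[C@@]2(CO)[C@H](CO[Si](c3ccccc3)(c4ccccc4)C(C)(C)C)[C@@H](O[Si](C)(C)C(C)(C)C)CC=C2C | intermediate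
17 | 9,10-α-epoxide of 16 | c1ccccc1/C=C/C[C@@]2(CO)[C@H](CO[Si](c3ccccc3)(c4ccccc4)C(C)(C)C)[C@@H](O[Si](C)(C)C(C)(C)C)C[C@@H]5O[C@]25C | intermediate
18 | diol (C1–OH; C10: OH α, CH3 β) | c1ccccc1/C=C/C[C@@]2(CO)[C@H](CO[Si](c3ccccc3)(c4ccccc4)C(C)(C)C)[C@@H](O[Si](C)(C)C(C)(C)C)CC[C@]2(C)O | intermediate
19 | C1 tosylate of 18 | c1ccccc1/C=C/C[C@@]2(COS(=O)(=O)c3ccc(C)cc3)[C@H](CO[Si](c4ccccc4)(c5ccccc5)C(C)(C)C)[C@@H](O[Si](C)(C)C(C)(C)C)CC[C@]2(C)O | intermediate
20 | triol tosylate (C6–CH2OH α, C7–OH β, C10–OH α; C5: CH2OTs α, cinnamyl β) | c1ccccc1/C=C/C[C@@]2(COS(=O)(=O)c3ccc(C)cc3)[C@H](CO)[C@@H](O)CC[C@]2(C)O | intermediate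
21 | 2-(diethoxyphosphoryl)propanoic acid | CCOP(=O)(OCC)C(C)C(=O)O | starting material
22 | C6–CH2O 2-(diethoxyphosphoryl)propanoate of 20 (C7–OH free) | c1ccccc1/C=C/C[C@@]2(COS(=O)(=O)c3ccc(C)cc3)[C@H](COC(=O)C(C)P(=O)(OCC)OCC)[C@@H](O)CC[C@]2(C)O | intermediate
23 | C7 ketone of 22 | c1ccccc1/C=C/C[C@@]2(COS(=O)(=O)c3ccc(C)cc3)[C@H](COC(=O)C(C)P(=O)(OCC)OCC)C(=O)CC[C@]2(C)O | intermediate
24 | bicyclic α,β-unsaturated δ-lactone (C7=C(CH3)–C(=O)–O–CH2–C6; C5 and C10 as 20) | c1ccccc1/C=C/C[C@@]2(COS(=O)(=O)c3ccc(C)cc3)[C@@H]4COC(=O)C(C)=C4CC[C@]2(C)O | intermediate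
25 | (Z)-Weinreb amide (C7=C(CH3)C(=O)N(OMe)Me, carbonyl cis to C6; C6–CH2OH) | c1ccccc1/C=C/C[C@@]2(COS(=O)(=O)c3ccc(C)cc3)[C@H](CO)/C(=C(/C)C(=O)N(C)OC)CC[C@]2(C)O | intermediate
26 | iodide of 25 (C6–CH2I) | c1ccccc1/C=C/C[C@@]2(COS(=O)(=O)c3ccc(C)cc3)[C@H](CI)/C(=C(/C)C(=O)N(C)OC)CC[C@]2(C)O | intermediate
27 | C6-allyl Weinreb amide | c1ccccc1/C=C/C[C@@]2(COS(=O)(=O)c3ccc(C)cc3)[C@H](CC=C)/C(=C(/C)C(=O)N(C)OC)CC[C@]2(C)O | intermediate
28 | B-[3-(C6)propyl]-9-borabicyclo[3.3.1]nonane adduct of 27 | c1ccccc1/C=C/C[C@@]2(COS(=O)(=O)c3ccc(C)cc3)[C@H](CCCB4C5CCCC4CCC5)/C(=C(/C)C(=O)N(C)OC)CC[C@]2(C)O | intermediate (not isolated)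
29 | C6 3-hydroxypropyl Weinreb amide (C10–OH free) | c1ccccc1/C=C/C[C@@]2(COS(=O)(=O)c3ccc(C)cc3)[C@H](CCCO)/C(=C(/C)C(=O)N(C)OC)CC[C@]2(C)O | intermediate
30 | bis(triethylsilyl) ether of 29 | c1ccccc1/C=C/C[C@@]2(COS(=O)(=O)c3ccc(C)cc3)[C@H](CCCO[Si](CC)(CC)CC)/C(=C(/C)C(=O)N(C)OC)CC[C@]2(C)O[Si](CC)(CC)CC | intermediate
31 | prop-2-yn-1-ol | C#CCO | starting material
32 | (E)-alkenylalane, dimethylaluminium alkoxide of 3-(dimethylalumanyl)-2-methylprop-2-en-1-ol | C[Al](C)OC/C(C)=C/[Al](C)C | intermediate (not isolated)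
33 | (E)-3-iodo-2-methylprop-2-en-1-ol | OC/C(C)=C/I | intermediate
34 | (E)-3-iodo-2-methylprop-2-enal | O=C/C(C)=C/I | intermediate
35 | geranyl bromide | CC(C)=CCC/C(C)=C/CBr | starting material
36 | triethyl phosphite | CCOP(OCC)OCC | starting material
37 | diethyl [(2E)-3,7-dimethylocta-2,6-dien-1-yl]phosphonate | CC(C)=CCC/C(C)=C/CP(=O)(OCC)OCC | intermediate
38 | (1E,3E,5E)-1-iodo-2,6,10-trimethylundeca-1,3,5,9-tetraene | CC(C)=CCC/C(C)=C/C=C/C(C)=C/I | intermediate
39 | vicinal diol from the cinnamyl alkene of 30 (diol stereoisomers) | OC(c1ccccc1)C(O)C[C@@]2(COS(=O)(=O)c3ccc(C)cc3)[C@H](CCCO[Si](CC)(CC)CC)/C(=C(/C)C(=O)N(C)OC)CC[C@]2(C)O[Si](CC)(CC)CC | intermediate (not isolated)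
40 | aldehyde (C5–CH2–CHO; C3 = CHO) | O=CC[C@@]2(COS(=O)(=O)c3ccc(C)cc3)[C@H](CCCO[Si](CC)(CC)CC)/C(=C(/C)C(=O)N(C)OC)CC[C@]2(C)O[Si](CC)(CC)CC | intermediate
41 | tetraenyl allylic alcohol (C3 epimers) | CC(C)=CCC/C(C)=C/C=C/C(C)=C/C(O)C[C@@]2(COS(=O)(=O)c3ccc(C)cc3)[C@H](CCCO[Si](CC)(CC)CC)/C(=C(/C)C(=O)N(C)OC)CC[C@]2(C)O[Si](CC)(CC)CC | intermediate
42 | tetraenyl ketone (C3=O) | CC(C)=CCC/C(C)=C/C=C/C(C)=C/C(=O)C[C@@]2(COS(=O)(=O)c3ccc(C)cc3)[C@H](CCCO[Si](CC)(CC)CC)/C(=C(/C)C(=O)N(C)OC)CC[C@]2(C)O[Si](CC)(CC)CC | intermediate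
43 | (3R)-allylic alcohol | CC(C)=CCC/C(C)=C/C=C/C(C)=C/[C@H](O)C[C@@]2(COS(=O)(=O)c3ccc(C)cc3)[C@H](CCCO[Si](CC)(CC)CC)/C(=C(/C)C(=O)N(C)OC)CC[C@]2(C)O[Si](CC)(CC)CC | intermediate
44 | (3R,5S,6R,10S)-spiro-tetrahydrofuran, bis(triethylsilyl) ether, Weinreb amide | CC(C)=CCC/C(C)=C/C=C/C(C)=C/[C@H]1C[C@@]2(CO1)[C@H](CCCO[Si](CC)(CC)CC)/C(=C(/C)C(=O)N(C)OC)CC[C@]2(C)O[Si](CC)(CC)CC | intermediate
45 | diol Weinreb amide (target with C(=O)N(OMe)Me in place of CHO) | CC(C)=CCC/C(C)=C/C=C/C(C)=C/[C@H]1C[C@@]2(CO1)[C@H](CCCO)/C(=C(/C)C(=O)N(C)OC)CC[C@]2(C)O | intermediate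
46 | (2Z)-2-{(3R,5S,6R,10S)-10-hydroxy-6-(3-hydroxypropyl)-10-methyl-3-[(1E,3E,5E)-2,6,10-trimethylundeca-1,3,5,9-tetraen-1-yl]-2-oxaspiro[4.5]decan-7-ylidene}propanal | CC(C)=CCC/C(C)=C/C=C/C(C)=C/[C@H]1C[C@@]2(CO1)[C@H](CCCO)/C(=C(/C)C=O)CC[C@]2(C)O | target

**Totals**
Total step count: 33. Longest linear sequence: 29 steps (steps 1–22, then 27–33); the iodide branch is steps 23–26.

**Three steps most likely to fail**

Step 17 (intramolecular HWE on a hindered ketone to a tetrasubstituted alkene; β-elimination of the acyloxy group competes). The fallback sets out from triol 20 and comes back at lactone 24. The primary hydroxyl is acylated with 2-bromopropanoyl bromide/pyridine to give bromo ester F1. Dess–Martin oxidation gives bromo ketone F2. SmI2 (THF, −78 °C) then triggers an intramolecular Reformatsky aldol to β-hydroxy lactone F3. Trifluoroacetylation and DBU-induced elimination (the transient C10 trifluoroacetate is removed with K2CO3/MeOH) give 24, the ring again dictating the alkene geometry.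

Step 20 (the primary iodide sits next to the Z-amide carbonyl, whose oxygen can displace iodide and re-form the lactone before the cuprate reacts). The fallback sets out from lactone 24 and comes back at 27. The lactone is saponified (LiOH) and the carboxylate methylated in situ (MeI) to hydroxy ester F4, whose ester carbonyl is a much poorer neighbouring group. Appel iodination gives iodo ester F5, the divinylcuprate gives allyl ester F6, and Me2AlN(OMe)Me converts this ester into 27.

Step 6 (peracid may attack the α- rather than the γ-carbon of the dienol ether). The fallback sets out from silyl dienol ether 10 and comes back at 11. A [4+2] photooxygenation (O2, tetraphenylporphyrin, visible light, −78 °C) gives endoperoxide F7, which can only place oxygen at C7 and C10. Thiourea reduction of the O–O bond with loss of silanol gives 11.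

**Further compounds**
F1 | step 17 | 2-bromopropanoate of triol 20 at C6–CH2OH (C7–OH free) | c1ccccc1/C=C/C[C@@]2(COS(=O)(=O)c3ccc(C)cc3)[C@H](COC(=O)C(C)Br)[C@@H](O)CC[C@]2(C)O
F2 | step 17 | C7 ketone of F1 | c1ccccc1/C=C/C[C@@]2(COS(=O)(=O)c3ccc(C)cc3)[C@H](COC(=O)C(C)Br)C(=O)CC[C@]2(C)O
F3 | step 17 | β-hydroxy δ-lactone (C7 tertiary OH; new centres unassigned) | c1ccccc1/C=C/C[C@@]2(COS(=O)(=O)c3ccc(C)cc3)[C@@H]4COC(=O)C(C)C4(O)CC[C@]2(C)O
F4 | step 20 | methyl (Z)-ester analogue of 25 (C6–CH2OH) | c1ccccc1/C=C/C[C@@]2(COS(=O)(=O)c3ccc(C)cc3)[C@H](CO)/C(=C(/C)C(=O)OC)CC[C@]2(C)O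
F5 | step 20 | iodide of F4 | c1ccccc1/C=C/C[C@@]2(COS(=O)(=O)c3ccc(C)cc3)[C@H](CI)/C(=C(/C)C(=O)OC)CC[C@]2(C)O
F6 | step 20 | C6-allyl methyl (Z)-ester | c1ccccc1/C=C/C[C@@]2(COS(=O)(=O)c3ccc(C)cc3)[C@H](CC=C)/C(=C(/C)C(=O)OC)CC[C@]2(C)O
F7 | step 6 | C7,C10-endoperoxide of 10 (peroxide bridge on the β face) | c1ccccc1/C=C/C[C@@]2(C(=O)OC)[C@H](CO[Si](c3ccccc3)(c4ccccc4)C(C)(C)C)[C@H]5OO[C@]2(O[Si](C)(C)C(C)(C)C)C=C5
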